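## Retrosynthetic overview

1. Feature: in ring A the quaternary C(CH3)2 carbon stands between two carbonyl-level ring carbons. One of them is the direct neighbour of the ring carbon that holds the CH2 bridge to C6 of the chromene. Breaking the bond from C(CH3)2 to that carbonyl carbon turns ring A into an isopropyl ketone plus an ester, which is a 6-isopropyl-4-oxygenated 2-pyrone carrying the bridge on C3.
2. End game (steps 10–12): MOM removal ⇐ C-propanoylation of the last free ring A CH ⇐ trione 18 ⇐ its methyl enol ether 17.
3. Key disconnection (step 9): 17 ⇐ 4-methoxypyrone 15, by methoxide opening and Claisen closure from the isopropyl methine carbon. The pyrone oxygen is methylated for this step only. The free hydroxypyrone would sit as an anion inert to methoxide, and its opened chain would lose the proton next to the ester and so switch the electrophile off.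
4. Bridge (step 7): C3 of pyrone 4 (from methyl acetoacetate dianion and methyl isobutyrate) is reductively alkylated with chromene aldehyde 12. Aldehyde 12 comes from phloropropiophenone 5 and prenal 7, and a 4-O-MOM group steers the pyran closure to the oxygen next to the propanoyl carbon.
5. Ring order: pyrone ring (step 2) and chromene pyran ring (step 4) in parallel, union (step 7), then conversion of the pyrone ring into carbocyclic ring A (step 9).

Key step: step 9

Assumption: the enolised di- and tricarbonyl compounds (4, 14, 17–21) are each drawn as one tautomer, the tautomers being in rapid equilibrium; the target has no stereocentre.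

## Route

Step 1
Reactants: 1 methyl acetoacetate; 2 methyl isobutyrate
Product: 3 methyl 6-methyl-3,5-dioxoheptanoate
Conditions: 1 (2 equiv), NaH then n-BuLi, THF, 0 °C; 2 (1 equiv), 0 → 23 °C; aq HCl
Reagents that add atoms: none
Why: γ-Acylation of a β-keto ester dianion (crossed Claisen condensation): the terminal carbanion of the dianion of 1 is the most nucleophilic site and attacks ester 2, while the surplus dianion takes up the acidic proton of the 3,5-dioxo ester as it forms.

Step 2
Reactants: 3 methyl 6-methyl-3,5-dioxoheptanoate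
Product: 4 4-hydroxy-6-(propan-2-yl)-2H-pyran-2-one
Conditions: DBU (1.5 equiv), toluene, 110 °C; aq HCl
Reagents that add atoms: none
Why: Base-induced lactonisation of a 3,5-dioxo ester: the enolate oxygen at C5 attacks the ester carbonyl, methoxide leaves, and the stabilised 4-hydroxy-2-pyrone anion draws the equilibrium over.

Step 3
Reactants: 5 1-(2,4,6-trihydroxyphenyl)propan-1-one
Product: 6 1-[2,6-dihydroxy-4-(methoxymethoxy)phenyl]propan-1-one
Conditions: MOMCl (1.0 equiv), iPr2NEt (1.1 equiv), THF, 0 °C
Reagents that add atoms: chloromethyl methyl ether, COCCl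
Why: Selective O-alkylation (Williamson-type acetal formation): the 4-hydroxyl is the only one not tied into a hydrogen bond with the ketone and is the most acidic, so one equivalent of MOMCl should react there first, and over-protected material is removed by chromatography.

Step 4
Reactants: 6 1-[2,6-dihydroxy-4-(methoxymethoxy)phenyl]propan-1-one; 7 3-methylbut-2-enal
Product: 9 1-[7-hydroxy-5-(methoxymethoxy)-2,2-dimethyl-2H-chromen-8-yl]propan-1-one, via oxatriene 8 (not isolated)
Conditions: 7 (1.3 equiv), ethylenediammonium diacetate (20 mol %), toluene, 110 °C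
Reagents that add atoms: none
Why: Amine-salt-catalysed chromenylation (Knoevenagel-type condensation at a ring carbon, then oxa-6π electrocyclisation of 8): the two free hydroxyls of 6 are equivalent and O4 is blocked, so the pyran ring can close only on the oxygen next to the propanoyl-bearing carbon, which fixes the 8-acyl pattern of the target.

Step 5
Reactants: 9 1-[7-hydroxy-5-(methoxymethoxy)-2,2-dimethyl-2H-chromen-8-yl]propan-1-one
Product: 11 7-hydroxy-5-(methoxymethoxy)-2,2-dimethyl-8-propanoyl-2H-chromene-6-carbaldehyde, via salicyl alcohol 10 (not isolated)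
Conditions: MgCl2 (3 equiv), Et3N (5 equiv), (CH2O)n (8 equiv), MeCN, 80 °C; aq citric acid
Reagents that add atoms: paraformaldehyde (reacts as formaldehyde), C=O
Why: Magnesium-mediated ortho-formylation of a phenol (Casnati–Skattebøl reaction): the magnesium phenoxide delivers formaldehyde to C6, the only free ring position, and a second formaldehyde oxidises salicyl alcohol 10 by hydride transfer, while the non-acidic medium spares the MOM ether and avoids the chromone formation that Vilsmeier reagents cause with ortho-hydroxyaryl ketones.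

Step 6
Reactants: 11 7-hydroxy-5-(methoxymethoxy)-2,2-dimethyl-8-propanoyl-2H-chromene-6-carbaldehyde
Product: 12 5,7-bis(methoxymethoxy)-2,2-dimethyl-8-propanoyl-2H-chromene-6-carbaldehyde
Conditions: NaH (1.3 equiv), MOMCl (1.5 equiv), DMF, 0 → 23 °C
Reagents that add atoms: chloromethyl methyl ether, COCCl
Why: Williamson-type O-alkylation: the doubly chelated 7-hydroxyl is fully deprotonated by NaH and the phenoxide is trapped by the very reactive MOMCl, so that no free phenol remains that could fragment the bridge in base later.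

Step 7
Reactants: 12 5,7-bis(methoxymethoxy)-2,2-dimethyl-8-propanoyl-2H-chromene-6-carbaldehyde; 4 4-hydroxy-6-(propan-2-yl)-2H-pyran-2-one
Product: 14 3-{[5,7-bis(methoxymethoxy)-2,2-dimethyl-8-propanoyl-2H-chromen-6-yl]methyl}-4-hydroxy-6-(propan-2-yl)-2H-pyran-2-one, via arylidene pyrandione 13 (not isolated)
Conditions: diethyl 2,6-dimethyl-1,4-dihydropyridine-3,5-dicarboxylate (Hantzsch ester, 1.2 equiv), L-proline (20 mol %), CH2Cl2, 23 → 40 °C
Reagents that add atoms: none
Why: Three-component organocatalytic reductive alkylation: proline-catalysed Knoevenagel condensation at pyrone C3, the only nucleophilic carbon of 4, gives the electrophilic arylidene 13, which should take up hydride from the Hantzsch ester in a conjugate reduction before a second pyrone adds irreversibly.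

Step 8
Reactants: 14 3-{[5,7-bis(methoxymethoxy)-2,2-dimethyl-8-propanoyl-2H-chromen-6-yl]methyl}-4-hydroxy-6-(propan-2-yl)-2H-pyran-2-one
Product: 15 3-{[5,7-bis(methoxymethoxy)-2,2-dimethyl-8-propanoyl-2H-chromen-6-yl]methyl}-4-methoxy-6-(propan-2-yl)-2H-pyran-2-one
Conditions: Me2SO4 (1.2 equiv), K2CO3 (2 equiv), acetone, 56 °C
Reagents that add atoms: dimethyl sulfate, COS(=O)(=O)OC
Why: O-Methylation of a 4-hydroxy-2-pyrone with a hard electrophile and K2CO3, conditions that favour the 4-methoxy-2-pyrone over the 2-methoxy-4-pyrone; the cap makes the lactone neutral and thus open to methoxide, and it removes the acidic C–H that the opened chain would otherwise carry next to the ester.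

Step 9
Reactants: 15 3-{[5,7-bis(methoxymethoxy)-2,2-dimethyl-8-propanoyl-2H-chromen-6-yl]methyl}-4-methoxy-6-(propan-2-yl)-2H-pyran-2-one
Product: 17 2-{[5,7-bis(methoxymethoxy)-2,2-dimethyl-8-propanoyl-2H-chromen-6-yl]methyl}-5-hydroxy-3-methoxy-6,6-dimethylcyclohexa-2,4-dien-1-one, via opened keto ester 16 (not isolated)
Conditions: NaOMe (3 equiv), MeOH, 65 °C; then solvent change to DMSO (trace MeOH kept), 0.02 M, 100 °C; AcOH quench
Reagents that add atoms: sodium methoxide, [Na+].[O-]C (adds OCH3 to intermediate 16; the same group leaves again on closure to 17)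
Why: Proposed new method: methoxide adds to the lactone carbonyl of the neutral 4-methoxypyrone 15 and sets free the keto ester 16 as its conjugated dienolate, which equilibrates through traces of methanol with the less stable tetrasubstituted enolate of the isopropyl ketone, and the former methine carbon of this enolate attacks the ester carbonyl, methoxide leaves, and the bond from the C(CH3)2 carbon to the carbonyl carbon next to the bridge-bearing carbon closes ring A. The closest known reaction types are the alkoxide-induced Claisen recyclisation of 4-oxygenated 2-pyrones and 3,5-dioxoalkanoates to phloroglucinol derivatives and the enol lactone to cyclic 1,3-dione rearrangement, which have been run with primary or secondary carbanions only, whereas here a tertiary carbanion must build a quaternary carbon. The closure is 6-(enolendo)-exo-trig, an allowed mode, and the E double bond that 16 inherits from the pyrone ring keeps the ester and the ketone arm on the same side. No stereocentre is created. The step needs C-acylation from the least acidic position, and the substrate secures it as follows: the enol ether leaves no proton next to the ester, so the ester stays a neutral electrophile and only monoanions are involved; O-acylation merely returns 15 and is reversible; the more acidic CH2 carbon could only close a four-membered ring; and 17 alone is a vinylogous acid whose deprotonation takes it out of the equilibria. The MOM ethers prevent quinone methide fragmentation of the bridge in base, and the aryl ethyl ketone can only enolise reversibly, since ring closure from it would demand a meta-bridged eight-membered ring.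

Step 10
Reactants: 17 2-{[5,7-bis(methoxymethoxy)-2,2-dimethyl-8-propanoyl-2H-chromen-6-yl]methyl}-5-hydroxy-3-methoxy-6,6-dimethylcyclohexa-2,4-dien-1-one
Product: 18 2-{[5,7-bis(methoxymethoxy)-2,2-dimethyl-8-propanoyl-2H-chromen-6-yl]methyl}-3-hydroxy-4,4-dimethylcyclohex-2-ene-1,5-dione
Conditions: LiCl (10 equiv), DMSO, 120 °C; cold 1 M HCl
Reagents that add atoms: none
Why: SN2 dealkylation of a vinylogous methyl ester by chloride (Krapcho-type, LiCl in DMSO as used for methyl enol ethers of cyclic β-dicarbonyl compounds): the leaving group is the stabilised trione anion, the neutral medium spares the MOM ethers, and the methoxy group is gone before any phenol is freed that could displace it and close a xanthene.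

Step 11
Reactants: 18 2-{[5,7-bis(methoxymethoxy)-2,2-dimethyl-8-propanoyl-2H-chromen-6-yl]methyl}-3-hydroxy-4,4-dimethylcyclohex-2-ene-1,5-dione
Product: 20 2-{[5,7-bis(methoxymethoxy)-2,2-dimethyl-8-propanoyl-2H-chromen-6-yl]methyl}-3,5-dihydroxy-4,4-dimethyl-6-propanoylcyclohexa-2,5-dien-1-one, via enol propanoate 19 (not isolated)
Conditions: EtCOCl (1.1 equiv), Et3N (3 equiv), CH2Cl2, 0 °C; then 4-(dimethylamino)pyridine (0.3 equiv), 23 → 40 °C; cold dilute HCl
Reagents that add atoms: propanoyl chloride, CCC(=O)Cl
Why: O-Acylation followed by nucleophile-catalysed O-to-C acyl migration, the standard access to 2-acylcyclohexane-1,3-diones: the acylpyridinium/enolate pair recombines at carbon, acylation at the carbon that already bears the bridge is reversible, and only acylation at the free CH gives a strongly acidic triketone that is held as its ammonium salt.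

Step 12
Reactants: 20 2-{[5,7-bis(methoxymethoxy)-2,2-dimethyl-8-propanoyl-2H-chromen-6-yl]methyl}-3,5-dihydroxy-4,4-dimethyl-6-propanoylcyclohexa-2,5-dien-1-one
Product: 21 2-[(5,7-dihydroxy-2,2-dimethyl-8-propanoyl-2H-chromen-6-yl)methyl]-3,5-dihydroxy-4,4-dimethyl-6-propanoylcyclohexa-2,5-dien-1-one (CNP0277188.0)
Conditions: 3 M aq HCl, THF, 45 °C
Reagents that add atoms: none
Why: Acid hydrolysis of the two aryl MOM acetals in an aqueous medium that is mild enough for the 2,2-dimethylchromene and too mild for dehydrative xanthene closure between a phenol and a ring A enol.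

## Compound list

1 | methyl acetoacetate | CC(=O)CC(=O)OC | starting material
2 | methyl isobutyrate | CC(C)C(=O)OC | starting material
3 | methyl 6-methyl-3,5-dioxoheptanoate | COC(=O)CC(=O)CC(=O)C(C)C | intermediate
4 | 4-hydroxy-6-(propan-2-yl)-2H-pyran-2-one | CC(C)c1cc(O)cc(=O)o1 | intermediate
5 | 1-(2,4,6-trihydroxyphenyl)propan-1-one | CCC(=O)c1c(O)cc(O)cc1O | starting material
6 | 1-[2,6-dihydroxy-4-(methoxymethoxy)phenyl]propan-1-one | CCC(=O)c1c(O)cc(OCOC)cc1O | intermediate
7 | 3-methylbut-2-enal | CC(C)=CC=O | starting material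
8 | (6Z)-3-hydroxy-5-(methoxymethoxy)-6-(3-methylbut-2-en-1-ylidene)-2-propanoylcyclohexa-2,4-dien-1-one | CCC(=O)C1=C(O)C=C(OCOC)/C(=C/C=C(C)C)C1=O | intermediate
9 | 1-[7-hydroxy-5-(methoxymethoxy)-2,2-dimethyl-2H-chromen-8-yl]propan-1-one | CCC(=O)c1c(O)cc(OCOC)c2C=CC(C)(C)Oc12 | intermediate
10 | 1-[7-hydroxy-6-(hydroxymethyl)-5-(methoxymethoxy)-2,2-dimethyl-2H-chromen-8-yl]propan-1-one | CCC(=O)c1c(O)c(CO)c(OCOC)c2C=CC(C)(C)Oc12 | intermediate
11 | 7-hydroxy-5-(methoxymethoxy)-2,2-dimethyl-8-propanoyl-2H-chromene-6-carbaldehyde | CCC(=O)c1c(O)c(C=O)c(OCOC)c2C=CC(C)(C)Oc12 | intermediate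
12 | 5,7-bis(methoxymethoxy)-2,2-dimethyl-8-propanoyl-2H-chromene-6-carbaldehyde | CCC(=O)c1c(OCOC)c(C=O)c(OCOC)c2C=CC(C)(C)Oc12 | intermediate
13 | 3-{[5,7-bis(methoxymethoxy)-2,2-dimethyl-8-propanoyl-2H-chromen-6-yl]methylidene}-6-(propan-2-yl)-2H-pyran-2,4(3H)-dione (double-bond geometry not defined, immaterial) | CC(C)C1=CC(=O)C(=Cc2c(OCOC)c3c(c(C(=O)CC)c2OCOC)OC(C)(C)C=C3)C(=O)O1 | intermediate
14 | 3-{[5,7-bis(methoxymethoxy)-2,2-dimethyl-8-propanoyl-2H-chromen-6-yl]methyl}-4-hydroxy-6-(propan-2-yl)-2H-pyran-2-one | CC(C)c1cc(O)c(Cc2c(OCOC)c3c(c(C(=O)CC)c2OCOC)OC(C)(C)C=C3)c(=O)o1 | intermediate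
15 | 3-{[5,7-bis(methoxymethoxy)-2,2-dimethyl-8-propanoyl-2H-chromen-6-yl]methyl}-4-methoxy-6-(propan-2-yl)-2H-pyran-2-one | CC(C)c1cc(OC)c(Cc2c(OCOC)c3c(c(C(=O)CC)c2OCOC)OC(C)(C)C=C3)c(=O)o1 | intermediate
16 | methyl (2E)-2-{[5,7-bis(methoxymethoxy)-2,2-dimethyl-8-propanoyl-2H-chromen-6-yl]methyl}-3-methoxy-6-methyl-5-oxohept-2-enoate | COC(=O)/C(Cc1c(OCOC)c2c(c(C(=O)CC)c1OCOC)OC(C)(C)C=C2)=C(/OC)CC(=O)C(C)C | intermediate
17 | 2-{[5,7-bis(methoxymethoxy)-2,2-dimethyl-8-propanoyl-2H-chromen-6-yl]methyl}-5-hydroxy-3-methoxy-6,6-dimethylcyclohexa-2,4-dien-1-one | CC1(C)C(O)=CC(OC)=C(Cc2c(OCOC)c3c(c(C(=O)CC)c2OCOC)OC(C)(C)C=C3)C1=O | intermediate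
18 | 2-{[5,7-bis(methoxymethoxy)-2,2-dimethyl-8-propanoyl-2H-chromen-6-yl]methyl}-3-hydroxy-4,4-dimethylcyclohex-2-ene-1,5-dione | CC1(C)C(=O)CC(=O)C(Cc2c(OCOC)c3c(c(C(=O)CC)c2OCOC)OC(C)(C)C=C3)=C1O | intermediate
19 | 6-{[5,7-bis(methoxymethoxy)-2,2-dimethyl-8-propanoyl-2H-chromen-6-yl]methyl}-5-hydroxy-4,4-dimethyl-3-oxocyclohexa-1,5-dien-1-yl propanoate (one of the interconverting enol esters) | CCC(=O)OC1=CC(=O)C(C)(C)C(O)=C1Cc1c(OCOC)c2c(c(C(=O)CC)c1OCOC)OC(C)(C)C=C2 | intermediate
20 | 2-{[5,7-bis(methoxymethoxy)-2,2-dimethyl-8-propanoyl-2H-chromen-6-yl]methyl}-3,5-dihydroxy-4,4-dimethyl-6-propanoylcyclohexa-2,5-dien-1-one | CCC(=O)C1=C(O)C(C)(C)C(O)=C(Cc2c(OCOC)c3c(c(C(=O)CC)c2OCOC)OC(C)(C)C=C3)C1=O | intermediate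
21 | 2-[(5,7-dihydroxy-2,2-dimethyl-8-propanoyl-2H-chromen-6-yl)methyl]-3,5-dihydroxy-4,4-dimethyl-6-propanoylcyclohexa-2,5-dien-1-one | CCC(=O)C1=C(O)C(C)(C)C(O)=C(Cc2c(O)c3c(c(C(=O)CC)c2O)OC(C)(C)C=C3)C1=O | target

## Step count and risks

Total step count: 12.
Longest linear sequence: 10 steps (5 → 21, steps 3–12). The pyrone branch (steps 1–2) joins at step 7.

**Step 9 (key step).**
- What may go wrong: the hindered tertiary enolate may add too slowly to the tetrasubstituted β-methoxyacrylate ester. The system would then only shuttle between closed pyrone and opened dienolate.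
- Slow drains would operate meanwhile: retro-Claisen attack of methoxide on the isopropyl ketone, 1,6-addition of methoxide to the pyrone, and SN2 loss of the ester methyl group.
- Fallback (known chemistry): ring A is made by dearomatisation instead of from the pyrone. It sets out from 5, which is C,C-dimethylated with MeI and NaOMe in MeOH to 3,5-dihydroxy-4,4-dimethyl-2-propanoylcyclohexa-2,5-dien-1-one F1. F1 is separated from under- and over-methylated material.
- F1 is then reductively alkylated at its free ring CH with aldehyde 12 (Hantzsch ester, L-proline, CH2Cl2). This runs through 6-{[5,7-bis(methoxymethoxy)-2,2-dimethyl-8-propanoyl-2H-chromen-6-yl]methylidene}-3-hydroxy-4,4-dimethyl-2-propanoylcyclohex-2-ene-1,5-dione F2.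
- It comes back to the route at 20, before step 12.

**Step 5.**
- What may go wrong: the magnesium phenoxide may be tied up in a chelate with the neighbouring ketone. The salicyl alcohol stage may lose water and couple with unreacted phenol. Formaldehyde may add at the α-carbon of the ketone.
- Fallback: the bridge carbon is brought in as an aminomethyl group and the union runs through a quinone methide instead of an aldehyde. It sets out from 9. Mannich aminomethylation with dimethyl(methylidene)ammonium iodide in CH2Cl2 gives 1-{6-[(dimethylamino)methyl]-7-hydroxy-5-(methoxymethoxy)-2,2-dimethyl-2H-chromen-8-yl}propan-1-one F3.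
- Heated with pyrone 4 in dioxane, F3 loses dimethylamine to 5-(methoxymethoxy)-2,2-dimethyl-6-methylidene-8-propanoyl-2H-chromen-7(6H)-one F4.
- F4 is captured by C3 of 4 in a Michael addition to give 4-hydroxy-3-{[7-hydroxy-5-(methoxymethoxy)-2,2-dimethyl-8-propanoyl-2H-chromen-6-yl]methyl}-6-(propan-2-yl)-2H-pyran-2-one F5.
- Both acidic hydroxyls are then capped with MOMCl and iPr2NEt to give 3-{[5,7-bis(methoxymethoxy)-2,2-dimethyl-8-propanoyl-2H-chromen-6-yl]methyl}-4-(methoxymethoxy)-6-(propan-2-yl)-2H-pyran-2-one F6.
- The MOM group on the pyrone oxygen is the acetal of a vinylogous acid and far more labile than the aryl MOM ethers. It is removed alone with aqueous acetic acid at 23 °C.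
- It comes back to the route at 14, before step 8.

**Step 7.**
- What may go wrong: the Knoevenagel condensation of the doubly ortho-substituted, electron-rich aldehyde may be slow. A second pyrone may also capture the arylidene before hydride transfer.
- Fallback: the C–C bond is made by benzylic cation alkylation instead of carbonyl condensation. It sets out from 12. NaBH4 in MeOH at 0 °C reduces only the aldehyde, because the ketone is shielded by two ortho substituents. This gives 1-[6-(hydroxymethyl)-5,7-bis(methoxymethoxy)-2,2-dimethyl-2H-chromen-8-yl]propan-1-one F7.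
- This trialkoxybenzyl alcohol ionises in hexafluoroisopropanol at 40 °C without added acid. It alkylates C3 of pyrone 4 in a dehydrative Friedel–Crafts-type benzylation.
- It comes back to the route at 14.

## Further compounds

F1 | step 9 | 3,5-dihydroxy-4,4-dimethyl-2-propanoylcyclohexa-2,5-dien-1-one | CCC(=O)C1=C(O)C(C)(C)C(O)=CC1=O
F2 | step 9 | 6-{[5,7-bis(methoxymethoxy)-2,2-dimethyl-8-propanoyl-2H-chromen-6-yl]methylidene}-3-hydroxy-4,4-dimethyl-2-propanoylcyclohex-2-ene-1,5-dione | CCC(=O)C1=C(O)C(C)(C)C(=O)C(=Cc2c(OCOC)c3c(c(C(=O)CC)c2OCOC)OC(C)(C)C=C3)C1=O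
F3 | step 5 | 1-{6-[(dimethylamino)methyl]-7-hydroxy-5-(methoxymethoxy)-2,2-dimethyl-2H-chromen-8-yl}propan-1-one | CCC(=O)c1c(O)c(CN(C)C)c(OCOC)c2C=CC(C)(C)Oc12
F4 | step 5 | 5-(methoxymethoxy)-2,2-dimethyl-6-methylidene-8-propanoyl-2H-chromen-7(6H)-one | CCC(=O)C1=C2OC(C)(C)C=CC2=C(OCOC)C(=C)C1=O
F5 | step 5 | 4-hydroxy-3-{[7-hydroxy-5-(methoxymethoxy)-2,2-dimethyl-8-propanoyl-2H-chromen-6-yl]methyl}-6-(propan-2-yl)-2H-pyran-2-one | CC(C)c1cc(O)c(Cc2c(OCOC)c3c(c(C(=O)CC)c2O)OC(C)(C)C=C3)c(=O)o1
F6 | step 5 | 3-{[5,7-bis(methoxymethoxy)-2,2-dimethyl-8-propanoyl-2H-chromen-6-yl]methyl}-4-(methoxymethoxy)-6-(propan-2-yl)-2H-pyran-2-one | CC(C)c1cc(OCOC)c(Cc2c(OCOC)c3c(c(C(=O)CC)c2OCOC)OC(C)(C)C=C3)c(=O)o1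
F7 | step 7 | 1-[6-(hydroxymethyl)-5,7-bis(methoxymethoxy)-2,2-dimethyl-2H-chromen-8-yl]propan-1-one | CCC(=O)c1c(OCOC)c(CO)c(OCOC)c2C=CC(C)(C)Oc12
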